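**Retrosynthetic overview**
- Last bonds: the side-chain ketone by hydration of a tertiary propargylic alcohol, and the C8 ester by substitution of an iodolactone with retention (iodide → epoxide → carboxylate).
- The γ-lactone (second ring, closed last) comes from iodolactonisation of a cycloheptenyl acrylic acid; the exo-methylene comes from Mannich methylenation of the acetate side chain.
- The cycloheptene comes from zinc-mediated opening of a bromo 8-oxabicyclo[3.2.1]octane; the tertiary carbinol comes from exo-face addition of an alkynylcerium reagent made from (S)-but-3-yn-2-ol.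
- Key disconnection: a catalytic asymmetric dearomative (4+3) cycloaddition of a 3-substituted furan with a 2-silyloxyallyl cation builds the seven-membered carbocycle (first ring) together with its oxygen bridge.
- Building blocks: methyl furan-3-carboxylate (homologated once), 3-chlorobutan-2-one, (S)-but-3-yn-2-ol, (R)-2-methylbutanoic acid.

Assumption: the configuration is taken exactly as written in the SMILES, i.e. (3aS,5R,6S,7S,8S,8aR) in the ring system, 3S in the hydroxybutanoyl chain and 2R in the 2-methylbutanoate.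

**Step 1**
Reactants: 1 methyl furan-3-carboxylate
Product: 3 methyl 2-(furan-3-yl)acetate, via lithium 2-(furan-3-yl)ethynolate 2 (not isolated)
Conditions: CH2Br2, lithium 2,2,6,6-tetramethylpiperidide, THF, −78 °C; LiN(SiMe3)2; n-BuLi, −78 → 25 °C; then HCl, MeOH, 0 °C
Reagents that add atoms: dibromomethane, BrCBr; methanol, CO
Why: Kowalski ester homologation, in which LiCHBr2 adds to the ester, bromine–lithium exchange triggers the 1,2-shift to the ynolate and acidic methanol converts it through the ketene into the one-carbon-longer ester; any ring lithiation is reversed at the quench and no stereocenter is involved.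

**Step 2**
Reactants: 4 3-chlorobutan-2-one
Product: 5 [(3-chlorobut-1-en-2-yl)oxy]triethylsilane
Conditions: LiN(iPr)2, Et3SiCl (in situ quench), THF, −78 °C
Reagents that add atoms: chlorotriethylsilane, CC[Si](Cl)(CC)CC
Why: Kinetic deprotonation at the unhindered methyl group with internal O-silylation gives the less substituted silyl enol ether, an allylic chloride whose stereocenter is erased on ionisation in step 3.

**Step 3**
Reactants: 3 methyl 2-(furan-3-yl)acetate; 5 [(3-chlorobut-1-en-2-yl)oxy]triethylsilane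
Product: 7 methyl 2-[(1R,2S,5R)-2-methyl-3-oxo-8-oxabicyclo[3.2.1]oct-6-en-6-yl]acetate, via silyloxyallyl cation triflate 6 (not isolated)
Conditions: 3-{[3,5-bis(trifluoromethyl)phenyl]amino}-4-{[3,3-dimethyl-1-oxo-1-[2-(phenanthren-9-yl)pyrrolidin-1-yl]butan-2-yl]amino}cyclobut-3-ene-1,2-dione (10 mol %; the like diastereomer, its enantiomer chosen for the 1R,5R configuration of 7), Et3SiOSO2CF3 (10 mol %), 5 (1.5 equiv), toluene, −78 °C; then Et3N, 25 °C
Reagents that add atoms: none
Why: Proposed new method: Et3SiOSO2CF3 ionises the allylic C–Cl bond of 5 to the 2-silyloxyallyl cation 6, whose triflate counter-ion sits in a chiral hydrogen-bonded pocket that shields one face of the cation, the furan bonds first through C2 (its most nucleophilic carbon, next to the alkyl group) to the unsubstituted cation terminus and then through C5 to the methyl-bearing terminus in a compact (4+3) transition state, which dearomatises the furan and sets the regiochemistry (side chain at C6, methyl at C2), the equatorial methyl (2S, also the thermodynamic epimer under Et3N) and both bridgeheads (1R,5R) in one step while Et3SiCl leaves and the silyl triflate is regenerated, the closest known reaction types being the AgClO4- or ZnCl2-promoted (4+3) cycloaddition of 2-silyloxyallyl halides with furans and the hydrogen-bond-donor/silyl triflate co-catalysed enantioselective (4+3) cycloaddition of alkoxy-substituted silyloxyallyl cations.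

**Step 4**
Reactants: 7 methyl 2-[(1R,2S,5R)-2-methyl-3-oxo-8-oxabicyclo[3.2.1]oct-6-en-6-yl]acetate
Product: 8 methyl 2-[(1R,2S,5R,6S)-2-methyl-3-oxo-8-oxabicyclo[3.2.1]octan-6-yl]acetate
Conditions: H2 (1 atm), 10% Pd/C, EtOAc, 25 °C
Reagents that add atoms: none
Why: Heterogeneous syn-hydrogenation delivers both hydrogens to the exo face of the bridged alkene (the face of the oxygen bridge), so the CH2CO2Me group is pushed endo and C6 is set as S, with ketone and ester untouched.

**Step 5**
Reactants: 8 methyl 2-[(1R,2S,5R,6S)-2-methyl-3-oxo-8-oxabicyclo[3.2.1]octan-6-yl]acetate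
Product: 10 methyl 2-[(1R,2S,4R,5S,6S)-4-bromo-2-methyl-3-oxo-8-oxabicyclo[3.2.1]octan-6-yl]acetate, via axial bromide 9 (not isolated)
Conditions: LiN(iPr)2 (1.05 equiv), THF, −78 °C; N-bromosuccinimide (1.0 equiv); then LiN(SiMe3)2 (1.1 equiv), −78 °C; AcOH, −78 °C
Reagents that add atoms: N-bromosuccinimide, O=C1CCC(=O)N1Br
Why: Kinetic enolisation toward the less substituted α-CH2 (C4) and exo bromination of the lithium enolate give the axial bromide 9, and re-enolisation at the now most acidic CHBr position followed by kinetic protonation from the same open exo face leaves bromine equatorial (4R), anti-periplanar to the C5–O bridge bond as the ring opening in step 7 requires.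

**Step 6**
Reactants: 10 methyl 2-[(1R,2S,4R,5S,6S)-4-bromo-2-methyl-3-oxo-8-oxabicyclo[3.2.1]octan-6-yl]acetate; 11 (2S)-but-3-yn-2-ol
Product: 12 methyl 2-[(1R,2S,3R,4R,5S,6S)-4-bromo-3-hydroxy-3-[(3S)-3-hydroxybut-1-yn-1-yl]-2-methyl-8-oxabicyclo[3.2.1]octan-6-yl]acetate
Conditions: 11 (2.5 equiv), n-BuLi (5 equiv), THF, −78 °C; CeCl3, −78 °C; then 10; AcOH, −78 °C
Reagents that add atoms: none
Why: Organocerium 1,2-addition, in which the weakly basic dichlorocerium acetylide adds to the enolisable α-bromo ketone without proton transfer and enters from the exo face because the endo face is blocked by the ethano bridge and its endo CH2CO2Me group, which sets C3 as R (alkynyl syn to the oxygen bridge, hydroxyl endo), while the equatorial bromide, gauche to the new alkoxide, cannot close to an epoxide and the methyl ester survives at −78 °C.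

**Step 7**
Reactants: 12 methyl 2-[(1R,2S,3R,4R,5S,6S)-4-bromo-3-hydroxy-3-[(3S)-3-hydroxybut-1-yn-1-yl]-2-methyl-8-oxabicyclo[3.2.1]octan-6-yl]acetate
Product: 13 methyl 2-[(1S,4R,5S,6R)-4,6-dihydroxy-4-[(3S)-3-hydroxybut-1-yn-1-yl]-5-methylcyclohept-2-en-1-yl]acetate
Conditions: Zn dust, NH4Cl, EtOH/THF, 60 °C
Reagents that add atoms: none
Why: Boord-type reductive β-elimination, in which Zn inserts into the C–Br bond and expels the anti-periplanar bridging ether oxygen, opens the oxabicycle to the cyclohept-2-ene and frees the C6 hydroxyl with its configuration unchanged, whereas the gauche, unactivated tertiary hydroxyl is not lost and alkyne and ester are inert to Zn.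

**Step 8**
Reactants: 13 methyl 2-[(1S,4R,5S,6R)-4,6-dihydroxy-4-[(3S)-3-hydroxybut-1-yn-1-yl]-5-methylcyclohept-2-en-1-yl]acetate
Product: 16 methyl 2-[(1R,4R,5S,6R)-4,6-dihydroxy-4-[(3S)-3-hydroxybut-1-yn-1-yl]-5-methylcyclohept-2-en-1-yl]prop-2-enoate, via Mannich base 14 (not isolated), via ammonium iodide 15 (not isolated)
Conditions: LiN(iPr)2 (4.3 equiv), THF, −78 → −40 °C; N,N-dimethylmethyleneiminium iodide; then MeI, CH2Cl2, 25 °C; then aq. NaHCO3
Reagents that add atoms: N,N-dimethylmethyleneiminium iodide, C=[N+](C)C.[I-]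
Why: Mannich (Eschenmoser) α-methylenation, in which the ester enolate formed beside three lithium alkoxides is aminomethylated and N-methylation followed by mild base-induced E1cB loss of trimethylamine gives the 2-substituted acrylate without touching any stereocenter.

**Step 9**
Reactants: 16 methyl 2-[(1R,4R,5S,6R)-4,6-dihydroxy-4-[(3S)-3-hydroxybut-1-yn-1-yl]-5-methylcyclohept-2-en-1-yl]prop-2-enoate
Product: 18 (3aS,5R,6S,7R,8S,8aR)-5,7-dihydroxy-7-[(3S)-3-hydroxybut-1-yn-1-yl]-8-iodo-6-methyl-3-methylideneoctahydro-2H-cyclohepta[b]furan-2-one, via acrylic acid 17 (not isolated)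
Conditions: LiOH, THF/H2O, 25 °C; AcOH (to pH 6); then N-iodosuccinimide, MeCN, 0 °C, dark
Reagents that add atoms: lithium hydroxide, [Li+].[OH-]; N-iodosuccinimide, O=C1CCC(=O)N1I
Why: Saponification followed by iodolactonisation, in which the carboxyl group held on one face of the ring opens the iodonium ion of the cis-alkene anti in the 5-exo mode, gives the cis-fused α-methylene lactone (3aS,8aR) and places iodine at C8 (S) on the opposite face, trans to the neighbouring tertiary hydroxyl.

**Step 10**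
Reactants: 18 (3aS,5R,6S,7R,8S,8aR)-5,7-dihydroxy-7-[(3S)-3-hydroxybut-1-yn-1-yl]-8-iodo-6-methyl-3-methylideneoctahydro-2H-cyclohepta[b]furan-2-one; 19 (2R)-2-methylbutanoic acid
Product: 21 (3aS,5R,6S,7R,8S,8aR)-5,7-dihydroxy-7-[(3S)-3-hydroxybut-1-yn-1-yl]-6-methyl-3-methylidene-2-oxooctahydro-2H-cyclohepta[b]furan-8-yl (2R)-2-methylbutanoate, via alkynyl epoxide 20 (not isolated)
Conditions: Cs2CO3 (1.2 equiv), DMF, 25 °C; then 19 (5 equiv), 70 °C
Reagents that add atoms: none
Why: Substitution with retention by double inversion, in which Cs2CO3 closes the trans-iodohydrin to the epoxide 20 by intramolecular SN2 and the cesium carboxylate of 19 then opens it by SN2 at the secondary carbon from the face opposite to the oxirane oxygen, installs the (R)-2-methylbutanoate at C8 with the required 8S configuration, returns the tertiary hydroxyl at C7 and needs no selective acylation among the free hydroxyl groups.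

**Step 11**
Reactants: 21 (3aS,5R,6S,7R,8S,8aR)-5,7-dihydroxy-7-[(3S)-3-hydroxybut-1-yn-1-yl]-6-methyl-3-methylidene-2-oxooctahydro-2H-cyclohepta[b]furan-8-yl (2R)-2-methylbutanoate
Product: 23 (3aS,5R,6S,7S,8S,8aR)-5,7-dihydroxy-7-[(3S)-3-hydroxybutanoyl]-6-methyl-3-methylidene-2-oxooctahydro-2H-cyclohepta[b]furan-8-yl (2R)-2-methylbutanoate (CNP0291806.3), via alkylidene carbonate 22 (not isolated)
Conditions: AgOAc (10 mol %), 1,8-diazabicyclo[5.4.0]undec-7-ene (0.5 equiv), CO2 (1 atm), MeCN/H2O, 40 °C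
Reagents that add atoms: water, O
Why: CO2-mediated hydration of a tertiary propargylic alcohol, in which the carbonate formed from the C7 hydroxyl and CO2 attacks the AgOAc-activated alkyne in the 5-exo-dig mode so that oxygen is delivered only to the alkyne carbon next to C7 and hydrolysis of the alkylidene carbonate 22 releases CO2 and the α-hydroxy ketone with the preset 3S carbinol, while the secondary propargylic hydroxyl, lacking the gem-disubstitution that drives cyclisation, does not compete.

**Compound list**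
1 | methyl furan-3-carboxylate | COC(=O)c1ccoc1 | starting material
2 | lithium 2-(furan-3-yl)ethynolate (not isolated) | [Li+].[O-]C#Cc1ccoc1 | intermediate
3 | methyl 2-(furan-3-yl)acetate | COC(=O)Cc1ccoc1 | intermediate
4 | 3-chlorobutan-2-one (racemic) | CC(Cl)C(C)=O | starting material
5 | [(3-chlorobut-1-en-2-yl)oxy]triethylsilane (racemic) | C=C(O[Si](CC)(CC)CC)C(C)Cl | intermediate
6 | 3-[(triethylsilyl)oxy]but-3-en-2-ylium trifluoromethanesulfonate (not isolated) | C[CH+]C(=C)O[Si](CC)(CC)CC.[O-]S(=O)(=O)C(F)(F)F | intermediate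
7 | methyl 2-[(1R,2S,5R)-2-methyl-3-oxo-8-oxabicyclo[3.2.1]oct-6-en-6-yl]acetate | O=C1C[C@H]2O[C@H](C=C2CC(=O)OC)[C@@H]1C | intermediate
8 | methyl 2-[(1R,2S,5R,6S)-2-methyl-3-oxo-8-oxabicyclo[3.2.1]octan-6-yl]acetate | O=C1C[C@H]2O[C@H](C[C@H]2CC(=O)OC)[C@@H]1C | intermediate
9 | methyl 2-[(1R,2S,4S,5S,6S)-4-bromo-2-methyl-3-oxo-8-oxabicyclo[3.2.1]octan-6-yl]acetate (axial bromide, not isolated) | O=C1[C@@H](Br)[C@H]2O[C@H](C[C@H]2CC(=O)OC)[C@@H]1C | intermediate
10 | methyl 2-[(1R,2S,4R,5S,6S)-4-bromo-2-methyl-3-oxo-8-oxabicyclo[3.2.1]octan-6-yl]acetate (equatorial bromide) | O=C1[C@H](Br)[C@H]2O[C@H](C[C@H]2CC(=O)OC)[C@@H]1C | intermediate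
11 | (2S)-but-3-yn-2-ol | C#C[C@H](C)O | starting material
12 | methyl 2-[(1R,2S,3R,4R,5S,6S)-4-bromo-3-hydroxy-3-[(3S)-3-hydroxybut-1-yn-1-yl]-2-methyl-8-oxabicyclo[3.2.1]octan-6-yl]acetate | C[C@H](O)C#C[C@@]1(O)[C@H](Br)[C@H]2O[C@H](C[C@H]2CC(=O)OC)[C@@H]1C | intermediate
13 | methyl 2-[(1S,4R,5S,6R)-4,6-dihydroxy-4-[(3S)-3-hydroxybut-1-yn-1-yl]-5-methylcyclohept-2-en-1-yl]acetate | C[C@H](O)C#C[C@@]1(O)C=C[C@H](CC(=O)OC)C[C@@H](O)[C@@H]1C | intermediate
14 | methyl 3-(dimethylamino)-2-[(1R,4R,5S,6R)-4,6-dihydroxy-4-[(3S)-3-hydroxybut-1-yn-1-yl]-5-methylcyclohept-2-en-1-yl]propanoate (both epimers at C2 of the propanoate, not isolated) | C[C@H](O)C#C[C@@]1(O)C=C[C@H](C(CN(C)C)C(=O)OC)C[C@@H](O)[C@@H]1C | intermediate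
15 | trimethylammonium iodide formed from 14 with MeI (not isolated) | C[C@H](O)C#C[C@@]1(O)C=C[C@H](C(C[N+](C)(C)C)C(=O)OC)C[C@@H](O)[C@@H]1C.[I-] | intermediate
16 | methyl 2-[(1R,4R,5S,6R)-4,6-dihydroxy-4-[(3S)-3-hydroxybut-1-yn-1-yl]-5-methylcyclohept-2-en-1-yl]prop-2-enoate | C[C@H](O)C#C[C@@]1(O)C=C[C@H](C(=C)C(=O)OC)C[C@@H](O)[C@@H]1C | intermediate
17 | 2-[(1R,4R,5S,6R)-4,6-dihydroxy-4-[(3S)-3-hydroxybut-1-yn-1-yl]-5-methylcyclohept-2-en-1-yl]prop-2-enoic acid (not isolated) | C[C@H](O)C#C[C@@]1(O)C=C[C@H](C(=C)C(=O)O)C[C@@H](O)[C@@H]1C | intermediate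
18 | (3aS,5R,6S,7R,8S,8aR)-5,7-dihydroxy-7-[(3S)-3-hydroxybut-1-yn-1-yl]-8-iodo-6-methyl-3-methylideneoctahydro-2H-cyclohepta[b]furan-2-one | C=C1C(=O)O[C@@H]2[C@H]1C[C@@H](O)[C@H](C)[C@@](O)(C#C[C@H](C)O)[C@H]2I | intermediate
19 | (2R)-2-methylbutanoic acid | CC[C@@H](C)C(=O)O | starting material
20 | 7,8-epoxide of the lactone (oxirane from the C7 oxygen and C8, oxirane oxygen on the same face as the lactone ring oxygen; 5-hydroxy, 7-[(3S)-3-hydroxybut-1-yn-1-yl], 6-methyl, 3-methylidene; not isolated) | C=C1C(=O)O[C@@H]2[C@H]1C[C@@H](O)[C@H](C)[C@]3(C#C[C@H](C)O)O[C@H]23 | intermediate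
21 | (3aS,5R,6S,7R,8S,8aR)-5,7-dihydroxy-7-[(3S)-3-hydroxybut-1-yn-1-yl]-6-methyl-3-methylidene-2-oxooctahydro-2H-cyclohepta[b]furan-8-yl (2R)-2-methylbutanoate | C=C1C(=O)O[C@@H]2[C@H]1C[C@@H](O)[C@H](C)[C@@](O)(C#C[C@H](C)O)[C@H]2OC(=O)[C@H](C)CC | intermediate
22 | spiro cyclic carbonate of 21 (1,3-dioxolan-2-one from the C7 oxygen and the proximal alkyne carbon, (Z)-2-hydroxypropylidene at C4 of the dioxolanone; not isolated) | C=C1C(=O)O[C@@H]2[C@H]1C[C@@H](O)[C@H](C)[C@]3(OC(=O)O/C3=C\[C@H](C)O)[C@H]2OC(=O)[C@H](C)CC | intermediate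
23 | (3aS,5R,6S,7S,8S,8aR)-5,7-dihydroxy-7-[(3S)-3-hydroxybutanoyl]-6-methyl-3-methylidene-2-oxooctahydro-2H-cyclohepta[b]furan-8-yl (2R)-2-methylbutanoate | C=C1C(=O)O[C@@H]2[C@H]1C[C@@H](O)[C@H](C)[C@@](O)(C(=O)C[C@H](C)O)[C@H]2OC(=O)[C@H](C)CC | target

**Step count**
Total: 11 steps. Longest linear sequence: 10 steps (steps 1 and 3–11 from 1; the branch from 4 through steps 2–11 is equally long).

**Three steps most likely to fail**

Step 3. The cation could bond to the furan with the opposite regiochemistry, stop at Friedel–Crafts alkylation without closing the ring, or give low enantioselectivity. The fallback sets out from 3 and 4 and comes back at 7. Compounds 4 and 3 are stirred with Et3N in CF3CH2OH at 25 °C, which generates the free oxyallyl cation directly from the chloroketone without a silyl enol ether and without chiral control. This gives racemic 7, that is 7 together with its mirror image methyl 2-[(1S,2R,5S)-2-methyl-3-oxo-8-oxabicyclo[3.2.1]oct-6-en-6-yl]acetate F1. F1 is removed by preparative chromatography on a chiral stationary phase.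

Step 5. The second enolisation has to remove the equatorial hydrogen of the axial bromide 9. If the bromide stays axial, step 6 gives an epoxide and step 7 cannot open the bridge. The fallback sets out from 8 and comes back at 13, and it needs no halide. The kinetic lithium enolate of 8 (LiN(iPr)2, THF, −78 °C) is warmed to 0 °C so that it expels the bridging oxygen by E1cB elimination, and the alkoxide is trapped with tert-butyldimethylsilyl chloride to give methyl 2-[(1S,5S,6R)-6-[(tert-butyldimethylsilyl)oxy]-5-methyl-4-oxocyclohept-2-en-1-yl]acetate F2. Addition of the dichlorocerium acetylide of dilithiated 11 to the enone carbonyl, expected anti to the adjacent methyl group, gives methyl 2-[(1S,4R,5S,6R)-6-[(tert-butyldimethylsilyl)oxy]-4-hydroxy-4-[(3S)-3-hydroxybut-1-yn-1-yl]-5-methylcyclohept-2-en-1-yl]acetate F3. Bu4NF in THF then gives 13. The facial selectivity of this addition is less secure than in the bicycle, which is why it is the fallback.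

Step 10. Carboxylate attack at the hindered secondary epoxide carbon may be slow, and ionisation at the tertiary propargylic carbon would misdirect it. The fallback sets out from 16 and comes back at 23. It hydrates the alkyne first, so that the epoxide becomes an α,β-epoxy ketone that can only open at the β carbon and tolerates acid.
- 16 is hydrated with AgOAc, 1,8-diazabicyclo[5.4.0]undec-7-ene and CO2 in MeCN/H2O to methyl 2-[(1R,4R,5S,6R)-4,6-dihydroxy-4-[(3S)-3-hydroxybutanoyl]-5-methylcyclohept-2-en-1-yl]prop-2-enoate F4.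
- Me3SnOH in 1,2-dichloroethane at 70 °C cleaves the methyl ester without base to 2-[(1R,4R,5S,6R)-4,6-dihydroxy-4-[(3S)-3-hydroxybutanoyl]-5-methylcyclohept-2-en-1-yl]prop-2-enoic acid F5.
- N-iodosuccinimide in MeCN at 0 °C gives (3aS,5R,6S,7R,8S,8aR)-5,7-dihydroxy-7-[(3S)-3-hydroxybutanoyl]-8-iodo-6-methyl-3-methylideneoctahydro-2H-cyclohepta[b]furan-2-one F6.
- K2CO3 in MeCN at 0 °C closes it to the 7,8-epoxy ketone (oxirane from the C7 oxygen and C8, with the 3-hydroxybutanoyl group on the oxirane carbon C7) F7.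
- 19 with catalytic camphorsulfonic acid in CH2Cl2 at 25 °C opens F7 at C8 with inversion to give 23.

Further compounds
F1 | step 3 | methyl 2-[(1S,2R,5S)-2-methyl-3-oxo-8-oxabicyclo[3.2.1]oct-6-en-6-yl]acetate | O=C1C[C@@H]2O[C@@H](C=C2CC(=O)OC)[C@H]1C
F2 | step 5 | methyl 2-[(1S,5S,6R)-6-[(tert-butyldimethylsilyl)oxy]-5-methyl-4-oxocyclohept-2-en-1-yl]acetate | O=C1C=C[C@H](CC(=O)OC)C[C@@H](O[Si](C)(C)C(C)(C)C)[C@@H]1C
F3 | step 5 | methyl 2-[(1S,4R,5S,6R)-6-[(tert-butyldimethylsilyl)oxy]-4-hydroxy-4-[(3S)-3-hydroxybut-1-yn-1-yl]-5-methylcyclohept-2-en-1-yl]acetate | C[C@H](O)C#C[C@@]1(O)C=C[C@H](CC(=O)OC)C[C@@H](O[Si](C)(C)C(C)(C)C)[C@@H]1C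
F4 | step 10 | methyl 2-[(1R,4R,5S,6R)-4,6-dihydroxy-4-[(3S)-3-hydroxybutanoyl]-5-methylcyclohept-2-en-1-yl]prop-2-enoate | C[C@H](O)CC(=O)[C@@]1(O)C=C[C@H](C(=C)C(=O)OC)C[C@@H](O)[C@@H]1C
F5 | step 10 | 2-[(1R,4R,5S,6R)-4,6-dihydroxy-4-[(3S)-3-hydroxybutanoyl]-5-methylcyclohept-2-en-1-yl]prop-2-enoic acid | C[C@H](O)CC(=O)[C@@]1(O)C=C[C@H](C(=C)C(=O)O)C[C@@H](O)[C@@H]1C
F6 | step 10 | (3aS,5R,6S,7R,8S,8aR)-5,7-dihydroxy-7-[(3S)-3-hydroxybutanoyl]-8-iodo-6-methyl-3-methylideneoctahydro-2H-cyclohepta[b]furan-2-one | C=C1C(=O)O[C@@H]2[C@H]1C[C@@H](O)[C@H](C)[C@@](O)(C(=O)C[C@H](C)O)[C@H]2I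
F7 | step 10 | 7,8-epoxy ketone (oxirane from the C7 oxygen and C8; 5-hydroxy, 7-[(3S)-3-hydroxybutanoyl], 6-methyl, 3-methylidene lactone) | C=C1C(=O)O[C@@H]2[C@H]1C[C@@H](O)[C@H](C)[C@]3(C(=O)C[C@H](C)O)O[C@H]23
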